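## Retrosynthetic overview

1. Acid numbering is used for the target (C1 = CO2H, C2 S, C6 R). The C4 methylene is disconnected as a gem-bis(phenylsulfonyl) carbon, a CH2 linchpin that is removed reductively at the end; the furan is attached by B-alkyl Suzuki coupling of a C2 allyl group with a bought 3-halofuran.
2. C3–C4 bond and the C2 centre: chiral primary-amine-catalysed Michael addition of the bis-sulfone C–H to a 2-allylacrolein, ending in enantioselective enamine protonation (new step).
3. C5–C6 bond and the C6 centre (first stereocentre): diarylprolinol silyl ether-catalysed Michael addition of an achiral C8 alkenal to a vinyl bis-sulfone, followed by oxidation of the aldehyde to the methyl ester.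
4. The two aldehyde partners come from terminal C6 and C5 alkenals, by cross-metathesis (isopropylidene cap) and by α-methylenation with formaldehyde.
5. No ring is formed; the furan is the only ring and it is bought.

Assumption: the five small achiral building blocks are taken as catalogue compounds, and the new step 5 is written for the diamine enantiomer that gives 10 (the facial sense is checked in a model run).

## Route

Step 1
Reactants: 1 hex-5-enal; 2 2-methylbut-2-ene
Product: 3 6-methylhept-5-enal
Conditions: second-generation Grubbs catalyst RuCl2(=CHPh)(H2IMes)(PCy3) (2 mol%), 2 (10 equiv), CH2Cl2, 35 °C, 12 h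
Reagents that add atoms: none
Why: Olefin cross-metathesis of the terminal alkene with excess trisubstituted alkene caps the chain as the isopropylidene olefin and releases propene; the aldehyde is tolerated and no stereocentre is involved.

Step 2
Reactants: 3 6-methylhept-5-enal; 4 1,1-bis(phenylsulfonyl)ethylene
Product: 5 (2S)-2-[2,2-bis(phenylsulfonyl)ethyl]-6-methylhept-5-enal
Conditions: (R)-2-{bis[3,5-bis(trifluoromethyl)phenyl](trimethylsilyloxy)methyl}pyrrolidine (10 mol%), 3 (1.5 equiv), CHCl3, 0 °C, 3 h
Reagents that add atoms: none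
Why: Enamine-catalysed asymmetric Michael addition of a linear aldehyde to a doubly activated vinyl sulfone (Hayashi–Jørgensen catalysis); the diaryl(silyloxy)methyl group of the (R)-catalyst shields the Si face of the (E)-anti-enamine, so 4 adds to the Re face and the new centre is (S), the arrangement that becomes C6 (R) of the target.

Step 3
Reactants: 5 (2S)-2-[2,2-bis(phenylsulfonyl)ethyl]-6-methylhept-5-enal
Product: 7 methyl (2S)-2-[2,2-bis(phenylsulfonyl)ethyl]-6-methylhept-5-enoate, via methyl hemiacetal 6 (not isolated)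
Conditions: pyridinium dichromate (C5H5NH)2Cr2O7 (6 equiv), MeOH (6 equiv), DMF, rt, 20 h
Reagents that add atoms: methanol, CO
Why: Oxidative esterification through chromate oxidation of the methyl hemiacetal; the non-basic medium leaves the α-centre and the acidic bis-sulfone C–H untouched, and removing the aldehyde keeps it away from the amine catalyst of step 5 (7 is expected to crystallise, which allows an ee upgrade).

Step 4
Reactants: 8 pent-4-enal
Product: 9 2-methylidenepent-4-enal
Conditions: 37% aq. HCHO (1.0 equiv), pyrrolidine (10 mol%), EtCO2H (10 mol%), i-PrOH, 45 °C, 1 h; extracted into CH2Cl2 and used at once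
Reagents that add atoms: formaldehyde, C=O
Why: Amine/acid-catalysed Mannich condensation and elimination (α-methylenation of an aldehyde); no stereocentre is formed and the remote terminal alkene is inert.

Step 5
Reactants: 7 methyl (2S)-2-[2,2-bis(phenylsulfonyl)ethyl]-6-methylhept-5-enoate; 9 2-methylidenepent-4-enal
Product: 10 methyl (2S,6R)-6-formyl-2-(4-methylpent-3-en-1-yl)-4,4-bis(phenylsulfonyl)non-8-enoate
Conditions: N1,N1-diethyl-3,3-dimethylbutane-1,2-diamine·TfOH (20 mol%, whichever enantiomer leads to the 2S,6R adduct), 9 (2 equiv), CHCl3, 0 °C to rt, 24–48 h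
Reagents that add atoms: none
Why: Proposed new method: an iminium–enamine relay on an α-substituted acrolein with a carbon acid as nucleophile and a proton as the terminating electrophile, in which the primary amine condenses with 9 to an s-trans iminium ion, the freed NEt2 arm deprotonates the bis-sulfone C–H of 7 (pKa about 14), the ion-paired carbanion adds to the unsubstituted CH2 terminus (C3–C4 bond, quaternary C4), and the resulting Et2NH+ arm passes its proton intramolecularly to one face of the geometrically defined enamine to set the α-centre as (R) before hydrolysis; the closest known reaction types are primary–tertiary diamine-catalysed Friedel–Crafts and transfer-hydrogenation reactions of α-substituted acroleins with enantioselective enamine protonation, and secondary-amine-catalysed additions of bis(phenylsulfonyl)methane to β-substituted enals, whereas a sulfonyl carbanion has not been added to an α-branched acrolein with catalyst-controlled protonation.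

Step 6
Reactants: 10 methyl (2S,6R)-6-formyl-2-(4-methylpent-3-en-1-yl)-4,4-bis(phenylsulfonyl)non-8-enoate
Product: 11 (2R,6S)-6-(methoxycarbonyl)-10-methyl-4,4-bis(phenylsulfonyl)-2-(prop-2-en-1-yl)undec-9-enoic acid
Conditions: NaClO2 (3 equiv), NaH2PO4 (3 equiv), 2-methylbut-2-ene (20 equiv), t-BuOH/H2O 4:1, 0 °C to rt
Reagents that add atoms: sodium chlorite, [Na+].[O-]Cl=O
Why: Pinnick oxidation converts the α-branched aldehyde into the acid without epimerisation, the scavenger protects both alkenes from HOCl, and the oxidation is run before the chlorite-sensitive furan is present.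

Step 7
Reactants: 11 (2R,6S)-6-(methoxycarbonyl)-10-methyl-4,4-bis(phenylsulfonyl)-2-(prop-2-en-1-yl)undec-9-enoic acid; 12 3-bromofuran
Product: 14 (2R,6S)-2-[3-(furan-3-yl)propyl]-6-(methoxycarbonyl)-10-methyl-4,4-bis(phenylsulfonyl)undec-9-enoic acid, via alkylborane 13 (not isolated)
Conditions: 9-BBN (2.2 equiv), THF, 0 °C to rt; then 12 (1.5 equiv), PdCl2(dppf) (5 mol%), K3PO4 (3 M aq., 3 equiv), DMF, 50 °C; citric acid work-up
Reagents that add atoms: none
Why: 9-BBN hydroborates only the terminal alkene in the anti-Markovnikov sense (one further equivalent is consumed by the acid O–H, the trisubstituted alkene is far slower), and B-alkyl Suzuki–Miyaura coupling then joins the primary alkylborane to the 3-position of the furan without touching either stereocentre.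

Step 8
Reactants: 14 (2R,6S)-2-[3-(furan-3-yl)propyl]-6-(methoxycarbonyl)-10-methyl-4,4-bis(phenylsulfonyl)undec-9-enoic acid
Product: 16 (2S,6R)-2-[3-(furan-3-yl)propyl]-6-(methoxycarbonyl)-10-methylundec-9-enoic acid, via monosulfone 15 (not isolated)
Conditions: Mg turnings (15 equiv), MeOH, rt, 3–6 h; aq. NaH2PO4 work-up
Reagents that add atoms: none
Why: Reductive desulfonylation by electron transfer from magnesium cleaves each C–S bond in turn and methanol protonates the carbanion, leaving CH2 at C4; furan, alkene, ester and both stereocentres are untouched, and the descriptors change from (2R,6S) to (2S,6R) only because the CIP priorities change.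

## Compound list

1 | hex-5-enal | C=CCCCC=O | starting material
2 | 2-methylbut-2-ene | CC=C(C)C | starting material
3 | 6-methylhept-5-enal | CC(C)=CCCCC=O | intermediate
4 | 1,1-bis(phenylsulfonyl)ethylene | C=C(S(=O)(=O)c1ccccc1)S(=O)(=O)c1ccccc1 | starting material
5 | (2S)-2-[2,2-bis(phenylsulfonyl)ethyl]-6-methylhept-5-enal | O=C[C@@H](CCC=C(C)C)CC(S(=O)(=O)c1ccccc1)S(=O)(=O)c1ccccc1 | intermediate
6 | (2S)-2-[2,2-bis(phenylsulfonyl)ethyl]-1-methoxy-6-methylhept-5-en-1-ol (methyl hemiacetal, both C1 epimers) | COC(O)[C@@H](CCC=C(C)C)CC(S(=O)(=O)c1ccccc1)S(=O)(=O)c1ccccc1 | intermediate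
7 | methyl (2S)-2-[2,2-bis(phenylsulfonyl)ethyl]-6-methylhept-5-enoate | COC(=O)[C@@H](CCC=C(C)C)CC(S(=O)(=O)c1ccccc1)S(=O)(=O)c1ccccc1 | intermediate
8 | pent-4-enal | C=CCCC=O | starting material
9 | 2-methylidenepent-4-enal | C=CCC(=C)C=O | intermediate
10 | methyl (2S,6R)-6-formyl-2-(4-methylpent-3-en-1-yl)-4,4-bis(phenylsulfonyl)non-8-enoate | COC(=O)[C@@H](CCC=C(C)C)CC(S(=O)(=O)c1ccccc1)(S(=O)(=O)c1ccccc1)C[C@@H](CC=C)C=O | intermediate
11 | (2R,6S)-6-(methoxycarbonyl)-10-methyl-4,4-bis(phenylsulfonyl)-2-(prop-2-en-1-yl)undec-9-enoic acid | COC(=O)[C@@H](CCC=C(C)C)CC(S(=O)(=O)c1ccccc1)(S(=O)(=O)c1ccccc1)C[C@@H](CC=C)C(=O)O | intermediate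
12 | 3-bromofuran | Brc1ccoc1 | starting material
13 | 9-borabicyclo[3.3.1]nonan-9-yl (2R,6S)-2-[3-(9-borabicyclo[3.3.1]nonan-9-yl)propyl]-6-(methoxycarbonyl)-10-methyl-4,4-bis(phenylsulfonyl)undec-9-enoate (B-alkyl borane with the acid held as its acyloxyborane) | COC(=O)[C@@H](CCC=C(C)C)CC(S(=O)(=O)c1ccccc1)(S(=O)(=O)c1ccccc1)C[C@@H](CCCB1C2CCCC1CCC2)C(=O)OB1C2CCCC1CCC2 | intermediate
14 | (2R,6S)-2-[3-(furan-3-yl)propyl]-6-(methoxycarbonyl)-10-methyl-4,4-bis(phenylsulfonyl)undec-9-enoic acid | COC(=O)[C@@H](CCC=C(C)C)CC(S(=O)(=O)c1ccccc1)(S(=O)(=O)c1ccccc1)C[C@@H](CCCc1ccoc1)C(=O)O | intermediate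
15 | (2R,6S)-2-[3-(furan-3-yl)propyl]-6-(methoxycarbonyl)-10-methyl-4-(phenylsulfonyl)undec-9-enoic acid (both C4 epimers) | COC(=O)[C@@H](CCC=C(C)C)CC(S(=O)(=O)c1ccccc1)C[C@@H](CCCc1ccoc1)C(=O)O | intermediate
16 | (2S,6R)-2-[3-(furan-3-yl)propyl]-6-(methoxycarbonyl)-10-methylundec-9-enoic acid | COC(=O)[C@@H](CCC=C(C)C)CCC[C@@H](CCCc1ccoc1)C(=O)O | target

## Step count and risks

Total steps: 8. Longest linear sequence: 7 (steps 1, 2, 3, 5, 6, 7, 8); step 4 is a one-step side branch.

**Step 5 (the proposed new reaction).** The tertiary bis-sulfone is hindered and only moderately acidic, so the addition may be slow; the level and sense of the protonation are unproven; and the primary amine could epimerise the α-branched product if left too long. The fallback uses known chemistry, sets out from 7 and comes back at 10. Triethylamine-catalysed conjugate addition of 7 to acrolein (CH2Cl2, 0 °C to rt) gives the chain aldehyde methyl (2S)-2-(4-methylpent-3-en-1-yl)-7-oxo-4,4-bis(phenylsulfonyl)heptanoate F1. Its unbranched α-position is then allylated by the established organo-SOMO α-allylation: allyltrimethylsilane, 5-benzyl-2-tert-butyl-3-methylimidazolidin-4-one·TFA (20 mol%, the enantiomer that gives the 6R centre), ceric ammonium nitrate (NH4)2Ce(NO3)6, NaHCO3, DME, −20 °C. This delivers 10 under catalyst control.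

**Step 7 (hydroboration and Suzuki coupling on a free acid).** The acid consumes borane, and the aqueous base at 50 °C may partly hydrolyse the methyl ester. The fallback installs the furan before any acid exists; it sets out from 12 (and uses 7) and comes back at 14.
- Bought pent-4-en-1-ol is treated with 9-BBN (2.1 equiv) to give the bis-borane 9-{5-[(9-borabicyclo[3.3.1]nonan-9-yl)oxy]pentyl}-9-borabicyclo[3.3.1]nonane F2.
- Coupling of F2 with 12 (PdCl2(dppf), aq. K3PO4) gives 5-(furan-3-yl)pentan-1-ol F3.
- Dess–Martin oxidation gives 5-(furan-3-yl)pentanal F4.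
- Methylenation as in step 4 gives 5-(furan-3-yl)-2-methylidenepentanal F5.
- Addition of 7 under the step 5 conditions gives methyl (2S,6R)-6-formyl-9-(furan-3-yl)-2-(4-methylpent-3-en-1-yl)-4,4-bis(phenylsulfonyl)nonanoate F6.
- A buffered Pinnick oxidation with a large excess of 2 gives 14; the furan is exposed to chlorite here, which is why this is not the main route.

**Step 8 (double desulfonylation last).** Magnesium methoxide may epimerise the ester α-centre, and the second C–S cleavage can stall at 15. The fallback changes both the reductant and the order, so that the reduction is done on the furan-free acid and the coupling comes last; it sets out from 11 and comes back at 16. Buffered sodium amalgam (6% Na(Hg), Na2HPO4, MeOH/THF, −20 °C) reduces 11 through the monosulfone (2R,6S)-6-(methoxycarbonyl)-10-methyl-4-(phenylsulfonyl)-2-(prop-2-en-1-yl)undec-9-enoic acid F7 to (2S,6R)-6-(methoxycarbonyl)-10-methyl-2-(prop-2-en-1-yl)undec-9-enoic acid F8. 9-BBN (2.2 equiv) converts F8 into the bis-borane 9-borabicyclo[3.3.1]nonan-9-yl (2R,6R)-2-[3-(9-borabicyclo[3.3.1]nonan-9-yl)propyl]-6-(methoxycarbonyl)-10-methylundec-9-enoate F9. Coupling of F9 with 12 under the step 7 conditions gives 16.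

Further compounds
F1 | step 5 | methyl (2S)-2-(4-methylpent-3-en-1-yl)-7-oxo-4,4-bis(phenylsulfonyl)heptanoate | COC(=O)[C@@H](CCC=C(C)C)CC(S(=O)(=O)c1ccccc1)(S(=O)(=O)c1ccccc1)CCC=O
F2 | step 7 | 9-{5-[(9-borabicyclo[3.3.1]nonan-9-yl)oxy]pentyl}-9-borabicyclo[3.3.1]nonane | C(CCB1C2CCCC1CCC2)CCOB1C2CCCC1CCC2
F3 | step 7 | 5-(furan-3-yl)pentan-1-ol | OCCCCCc1ccoc1
F4 | step 7 | 5-(furan-3-yl)pentanal | O=CCCCCc1ccoc1
F5 | step 7 | 5-(furan-3-yl)-2-methylidenepentanal | C=C(CCCc1ccoc1)C=O
F6 | step 7 | methyl (2S,6R)-6-formyl-9-(furan-3-yl)-2-(4-methylpent-3-en-1-yl)-4,4-bis(phenylsulfonyl)nonanoate | COC(=O)[C@@H](CCC=C(C)C)CC(S(=O)(=O)c1ccccc1)(S(=O)(=O)c1ccccc1)C[C@@H](CCCc1ccoc1)C=O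
F7 | step 8 | (2R,6S)-6-(methoxycarbonyl)-10-methyl-4-(phenylsulfonyl)-2-(prop-2-en-1-yl)undec-9-enoic acid (both C4 epimers) | COC(=O)[C@@H](CCC=C(C)C)CC(S(=O)(=O)c1ccccc1)C[C@@H](CC=C)C(=O)O
F8 | step 8 | (2S,6R)-6-(methoxycarbonyl)-10-methyl-2-(prop-2-en-1-yl)undec-9-enoic acid | COC(=O)[C@@H](CCC=C(C)C)CCC[C@@H](CC=C)C(=O)O
F9 | step 8 | 9-borabicyclo[3.3.1]nonan-9-yl (2R,6R)-2-[3-(9-borabicyclo[3.3.1]nonan-9-yl)propyl]-6-(methoxycarbonyl)-10-methylundec-9-enoate | COC(=O)[C@@H](CCC=C(C)C)CCC[C@@H](CCCB1C2CCCC1CCC2)C(=O)OB1C2CCCC1CCC2
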